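Cuts: (a) the aryl–alkenyl bond C6(ring A)–CH= by a one-flask C–H borylation/Suzuki–Miyaura coupling, giving the 6-unsubstituted dihydrobenzofuran 15 and the E iodoalkene 16; (b) C2–C3 of the dihydrofuran by a rhodium carbene C–H insertion; (c) the ketone C–aryl bond (aryllithium 8 + aldehyde 5); (d) the benzylic C–O bond (Mitsunobu reaction of 3 with 4).
Forward: vanillin supplies both guaiacyl units (benzyl alcohol 3 and iodoalkene 16), ring A comes from 2,6-dihydroxybenzaldehyde and the resorcinol ring from 5-bromoresorcinol; the furan ring is closed at the diazo stage, the styryl arm is joined last, and one fluoride step frees all five phenols.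
Stereochemistry: C3 (S) is set by the chiral dirhodium catalyst in the insertion; C2 (S) follows by acid equilibration of the cis product to the trans isomer; the E alkene comes from a Takai olefination and a stereoretentive coupling.
Enabling feature: in 15, C6–H of ring A (the benzo ring of the benzofuran) is the only one of nine aryl C–H bonds with hydrogen on both neighbouring carbons (C5 and C7), and it lies meta to both ring A oxygens (O1 and the C4 oxygen). Iridium borylation should therefore pick the one carbon that electrophilic substitution cannot reach and turn it into the nucleophile, so no halogen handle is carried through the route.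
All phenols travel as triisopropylsilyl (TIPS) ethers, orthogonal to the two methyl ethers that stay in the target.

Key step: step 12

Remark: the sense of induction of Rh2(S-PTAD)4, dirhodium tetrakis[(S)-(1-adamantyl)(N-phthalimido)acetate], at C3 is assumed to be 3S for this substrate; if the insertion favours 3R, Rh2(R-PTAD)4 is used and nothing else changes.

Step 1
Reactants: 1 vanillin (4-hydroxy-3-methoxybenzaldehyde)
Product: 2 3-methoxy-4-(triisopropylsilyloxy)benzaldehyde
Conditions: TIPSCl, imidazole, DMF, rt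
Reagents that add atoms: triisopropylsilyl chloride (TIPSCl), CC(C)[Si](Cl)(C(C)C)C(C)C
Why: Imidazole-mediated silylation of the phenol is routine, and the hindered aryl silyl ether should survive the organolithium, hydrazine, acid and aqueous phosphate used later.

Step 2
Reactants: 2 3-methoxy-4-(triisopropylsilyloxy)benzaldehyde
Product: 3 [3-methoxy-4-(triisopropylsilyloxy)phenyl]methanol
Conditions: NaBH4, MeOH, 0 °C
Reagents that add atoms: none
Why: Hydride reduction of the aryl aldehyde to the benzylic alcohol is chemoselective and leaves the silyl ether intact.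

Step 3
Reactants: 3 [3-methoxy-4-(triisopropylsilyloxy)phenyl]methanol; 4 2,6-dihydroxybenzaldehyde
Product: 5 2-hydroxy-6-{[3-methoxy-4-(triisopropylsilyloxy)benzyl]oxy}benzaldehyde
Conditions: PPh3, DIAD, THF, 0 °C to rt
Reagents that add atoms: none
Why: In this Mitsunobu etherification the acidic phenol of 4 is alkylated by the activated benzylic alcohol, and the remaining hydroxyl, chelated to the formyl group, is far less nucleophilic, which should hold the reaction at the monoether.

Step 4
Reactants: 6 5-bromoresorcinol (5-bromobenzene-1,3-diol)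
Product: 7 1-bromo-3,5-bis(triisopropylsilyloxy)benzene
Conditions: TIPSCl, imidazole, DMF, rt
Reagents that add atoms: triisopropylsilyl chloride (TIPSCl), CC(C)[Si](Cl)(C(C)C)C(C)C
Why: Double silylation of the two equivalent phenols gives an aryl bromide whose oxygen groups sit meta to the halogen, so the derived aryllithium cannot undergo silyl migration.

Step 5
Reactants: 7 1-bromo-3,5-bis(triisopropylsilyloxy)benzene; 5 2-hydroxy-6-{[3-methoxy-4-(triisopropylsilyloxy)benzyl]oxy}benzaldehyde
Product: 9 racemic [3,5-bis(triisopropylsilyloxy)phenyl](2-hydroxy-6-{[3-methoxy-4-(triisopropylsilyloxy)benzyl]oxy}phenyl)methanol, via 3,5-bis(triisopropylsilyloxy)phenyllithium 8 (not isolated)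
Conditions: 7 (2.1 equiv), n-BuLi (2.1 equiv), THF, −78 °C; then 5, −78 to 0 °C; aq NH4Cl
Reagents that add atoms: none
Why: Bromine–lithium exchange gives the aryllithium, of which one equivalent deprotonates the phenol and the second adds to the aldehyde (1,2-addition); the carbinol centre forms as a racemate and is removed in step 6.

Step 6
Reactants: 9 racemic [3,5-bis(triisopropylsilyloxy)phenyl](2-hydroxy-6-{[3-methoxy-4-(triisopropylsilyloxy)benzyl]oxy}phenyl)methanol
Product: 10 [3,5-bis(triisopropylsilyloxy)phenyl](2-hydroxy-6-{[3-methoxy-4-(triisopropylsilyloxy)benzyl]oxy}phenyl)methanone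
Conditions: MnO2 (activated, excess), CH2Cl2, rt
Reagents that add atoms: none
Why: MnO2 oxidises the doubly benzylic alcohol selectively, and the product is stabilised by the hydrogen bond between the ortho hydroxyl and the carbonyl group.

Step 7
Reactants: 10 [3,5-bis(triisopropylsilyloxy)phenyl](2-hydroxy-6-{[3-methoxy-4-(triisopropylsilyloxy)benzyl]oxy}phenyl)methanone
Product: 11 hydrazone of ketone 10, 2-{hydrazinylidene[3,5-bis(triisopropylsilyloxy)phenyl]methyl}-3-{[3-methoxy-4-(triisopropylsilyloxy)benzyl]oxy}phenol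
Conditions: N2H4·H2O (excess), AcOH (cat.), EtOH, 80 °C
Reagents that add atoms: hydrazine, NN
Why: Hydrazone condensation should proceed because the hydrogen-bonded, near-planar ortho-hydroxy ketone is far more accessible than a ketone flanked by two protected oxygens, which is why the second ortho oxygen is left free up to this point.

Step 8
Reactants: 11 hydrazone of ketone 10
Product: 12 silyl ether hydrazone, {[3,5-bis(triisopropylsilyloxy)phenyl](2-{[3-methoxy-4-(triisopropylsilyloxy)benzyl]oxy}-6-(triisopropylsilyloxy)phenyl)methylidene}hydrazine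
Conditions: TIPSCl, imidazole, DMAP (cat.), DMF, 40 °C
Reagents that add atoms: triisopropylsilyl chloride (TIPSCl), CC(C)[Si](Cl)(C(C)C)C(C)C
Why: The bulky silyl chloride should silylate the phenol in preference to the weakly nucleophilic hydrazone NH2, removing the acidic O–H that would protonate the diazo carbon and leaving the benzylic ether CH2 as the only C–H bond within reach of the carbene.

Step 9
Reactants: 12 silyl ether hydrazone
Product: 14 (2R,3S)-3-[3,5-bis(triisopropylsilyloxy)phenyl]-2-[3-methoxy-4-(triisopropylsilyloxy)phenyl]-4-(triisopropylsilyloxy)-2,3-dihydro-1-benzofuran (2,3-cis), via diaryldiazomethane 13 (not isolated)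
Conditions: MnO2, CH2Cl2, 0 °C, filter; then Rh2(S-PTAD)4 (1 mol %), CH2Cl2, 0 °C
Reagents that add atoms: none
Why: MnO2 dehydrogenates the hydrazone to the diaryldiazomethane, and the derived donor/donor rhodium carbene inserts into the benzylic ether C–H bond five atoms away (1,5 C–H insertion, a known route to 2,3-diaryl-2,3-dihydrobenzofurans) through a concerted three-centre transition state in which the chiral carboxylate pocket selects the carbene face and sets C3 as S, while the concerted hydrogen delivery places the two aryl groups cis (C2 as R).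

Step 10
Reactants: 14 (2R,3S)-cis dihydrobenzofuran
Product: 15 (2S,3S)-3-[3,5-bis(triisopropylsilyloxy)phenyl]-2-[3-methoxy-4-(triisopropylsilyloxy)phenyl]-4-(triisopropylsilyloxy)-2,3-dihydro-1-benzofuran (2,3-trans)
Conditions: TFA, CH2Cl2, 0 °C to rt
Reagents that add atoms: none
Why: Acid reversibly ionises the C2–O bond to a benzylic cation stabilised by the para silyloxy group, and re-closure by the ring A phenol equilibrates C2 to the thermodynamically favoured trans isomer (2S) while C3, which is not involved, keeps its configuration (acid-mediated epimerisation of 2-aryl-2,3-dihydrobenzofurans).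

Step 11
Reactants: 2 3-methoxy-4-(triisopropylsilyloxy)benzaldehyde
Product: 16 (E)-[4-(2-iodoethenyl)-2-methoxyphenoxy]triisopropylsilane
Conditions: CrCl2, CHI3, THF/dioxane, 0 °C to rt
Reagents that add atoms: iodoform, IC(I)I
Why: In the Takai olefination the geminal dichromium species from iodoform and CrCl2 adds to the aldehyde and elimination of the β-oxychromium intermediate gives the E iodoalkene under steric control.

Step 12
Reactants: 15 (2S,3S)-trans dihydrobenzofuran; 17 bis(pinacolato)diboron; 16 (E)-[4-(2-iodoethenyl)-2-methoxyphenoxy]triisopropylsilane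
Product: 19 (2S,3S)-3-[3,5-bis(triisopropylsilyloxy)phenyl]-2-[3-methoxy-4-(triisopropylsilyloxy)phenyl]-6-{(E)-2-[3-methoxy-4-(triisopropylsilyloxy)phenyl]ethenyl}-4-(triisopropylsilyloxy)-2,3-dihydro-1-benzofuran, via C6 pinacol boronate of the trans core 18 (not isolated)
Conditions: [Ir(OMe)(cod)]2 (2 mol %), dtbpy (4 mol %), THF, 80 °C; volatiles removed; then Pd(dppf)Cl2 (5 mol %), K3PO4, dioxane/H2O, 70 °C
Reagents that add atoms: none
Why: An iridium tris(boryl) complex of 4,4'-di-tert-butyl-2,2'-bipyridine (trivalent iridium) cleaves the least hindered, most acidic aryl C–H bond and releases the aryl boronate 18 by C–B reductive elimination; after removal of volatile pinacolborane, zerovalent palladium inserts into the C–I bond of 16, the phosphate-activated boronate transfers the C6 aryl group to palladium, and reductive elimination forms the C6–CH= bond. The closest known reaction type is the one-pot, meta-selective iridium-catalysed C–H borylation/Suzuki–Miyaura coupling of 1,3-disubstituted arenes such as resorcinol diethers, which are borylated at C5. No ring is closed and no stereocentre is formed; C2 and C3 are remote and untouched, and the E geometry is carried over from 16 because oxidative addition, transmetalation and reductive elimination all proceed with retention at the alkenyl carbon. The step needs site selectivity for one of nine aryl C–H bonds: C6–H of ring A is the only one with hydrogen on both neighbouring carbons and it is meta to both ring A oxygens, whereas C5–H is screened by the C4 silyloxy group, C7–H is ortho to O1 and para to the C4 oxygen, and every C–H of the two pendant aryl rings has at least one ortho substituent. Chemoselectivity in the palladium stage is secured by the fast oxidative addition of the alkenyl iodide and by the stability of aryl triisopropylsilyl ethers to aqueous phosphate.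

Step 13
Reactants: 19 pentakis(triisopropylsilyl) ether of the target
Product: 20 bisisorhapontigenin B, 5-[(2S,3S)-4-hydroxy-2-(4-hydroxy-3-methoxyphenyl)-6-[(E)-2-(4-hydroxy-3-methoxyphenyl)ethenyl]-2,3-dihydro-1-benzofuran-3-yl]benzene-1,3-diol
Conditions: TBAF, AcOH, THF, 0 °C to rt
Reagents that add atoms: none
Why: Fluoride cleaves all five aryl Si–O bonds, and the acetic acid buffer protonates the phenoxides as they form, protecting the stilbene polyphenol from oxidation and from phenoxide-driven opening of the dihydrofuran, so that C2, C3 and the E alkene are unchanged.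

Compound list
1 | vanillin (4-hydroxy-3-methoxybenzaldehyde) | COc1cc(C=O)ccc1O | starting material
2 | 3-methoxy-4-(triisopropylsilyloxy)benzaldehyde | COc1cc(C=O)ccc1O[Si](C(C)C)(C(C)C)C(C)C | intermediate
3 | [3-methoxy-4-(triisopropylsilyloxy)phenyl]methanol | COc1cc(CO)ccc1O[Si](C(C)C)(C(C)C)C(C)C | intermediate
4 | 2,6-dihydroxybenzaldehyde | O=Cc1c(O)cccc1O | starting material
5 | 2-hydroxy-6-{[3-methoxy-4-(triisopropylsilyloxy)benzyl]oxy}benzaldehyde | O=Cc1c(O)cccc1OCc1ccc(O[Si](C(C)C)(C(C)C)C(C)C)c(OC)c1 | intermediate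
6 | 5-bromoresorcinol (5-bromobenzene-1,3-diol) | Oc1cc(O)cc(Br)c1 | starting material
7 | 1-bromo-3,5-bis(triisopropylsilyloxy)benzene | Brc1cc(O[Si](C(C)C)(C(C)C)C(C)C)cc(O[Si](C(C)C)(C(C)C)C(C)C)c1 | intermediate
8 | 3,5-bis(triisopropylsilyloxy)phenyllithium | [Li]c1cc(O[Si](C(C)C)(C(C)C)C(C)C)cc(O[Si](C(C)C)(C(C)C)C(C)C)c1 | intermediate
9 | racemic [3,5-bis(triisopropylsilyloxy)phenyl](2-hydroxy-6-{[3-methoxy-4-(triisopropylsilyloxy)benzyl]oxy}phenyl)methanol | OC(c1cc(O[Si](C(C)C)(C(C)C)C(C)C)cc(O[Si](C(C)C)(C(C)C)C(C)C)c1)c1c(O)cccc1OCc1ccc(O[Si](C(C)C)(C(C)C)C(C)C)c(OC)c1 | intermediate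
10 | [3,5-bis(triisopropylsilyloxy)phenyl](2-hydroxy-6-{[3-methoxy-4-(triisopropylsilyloxy)benzyl]oxy}phenyl)methanone | O=C(c1cc(O[Si](C(C)C)(C(C)C)C(C)C)cc(O[Si](C(C)C)(C(C)C)C(C)C)c1)c1c(O)cccc1OCc1ccc(O[Si](C(C)C)(C(C)C)C(C)C)c(OC)c1 | intermediate
11 | hydrazone of ketone 10 (free ortho phenol) | NN=C(c1cc(O[Si](C(C)C)(C(C)C)C(C)C)cc(O[Si](C(C)C)(C(C)C)C(C)C)c1)c1c(O)cccc1OCc1ccc(O[Si](C(C)C)(C(C)C)C(C)C)c(OC)c1 | intermediate
12 | silyl ether hydrazone (ortho phenol as triisopropylsilyl ether) | NN=C(c1cc(O[Si](C(C)C)(C(C)C)C(C)C)cc(O[Si](C(C)C)(C(C)C)C(C)C)c1)c1c(O[Si](C(C)C)(C(C)C)C(C)C)cccc1OCc1ccc(O[Si](C(C)C)(C(C)C)C(C)C)c(OC)c1 | intermediate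
13 | diaryldiazomethane from 12 | [N-]=[N+]=C(c1cc(O[Si](C(C)C)(C(C)C)C(C)C)cc(O[Si](C(C)C)(C(C)C)C(C)C)c1)c1c(O[Si](C(C)C)(C(C)C)C(C)C)cccc1OCc1ccc(O[Si](C(C)C)(C(C)C)C(C)C)c(OC)c1 | intermediate
14 | (2R,3S)-3-[3,5-bis(triisopropylsilyloxy)phenyl]-2-[3-methoxy-4-(triisopropylsilyloxy)phenyl]-4-(triisopropylsilyloxy)-2,3-dihydro-1-benzofuran (2,3-cis) | c1cc(O[Si](C(C)C)(C(C)C)C(C)C)c2c(c1)O[C@@H](c1ccc(O[Si](C(C)C)(C(C)C)C(C)C)c(OC)c1)[C@H]2c1cc(O[Si](C(C)C)(C(C)C)C(C)C)cc(O[Si](C(C)C)(C(C)C)C(C)C)c1 | intermediate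
15 | (2S,3S)-3-[3,5-bis(triisopropylsilyloxy)phenyl]-2-[3-methoxy-4-(triisopropylsilyloxy)phenyl]-4-(triisopropylsilyloxy)-2,3-dihydro-1-benzofuran (2,3-trans) | c1cc(O[Si](C(C)C)(C(C)C)C(C)C)c2c(c1)O[C@H](c1ccc(O[Si](C(C)C)(C(C)C)C(C)C)c(OC)c1)[C@H]2c1cc(O[Si](C(C)C)(C(C)C)C(C)C)cc(O[Si](C(C)C)(C(C)C)C(C)C)c1 | intermediate
16 | (E)-[4-(2-iodoethenyl)-2-methoxyphenoxy]triisopropylsilane | COc1cc(/C=C/I)ccc1O[Si](C(C)C)(C(C)C)C(C)C | intermediate
17 | bis(pinacolato)diboron | CC1(C)OB(OC1(C)C)B1OC(C)(C)C(C)(C)O1 | starting material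
18 | C6 pinacol boronate of 15, (2S,3S) | CC1(C)OB(OC1(C)C)c1cc(O[Si](C(C)C)(C(C)C)C(C)C)c2c(c1)O[C@H](c1ccc(O[Si](C(C)C)(C(C)C)C(C)C)c(OC)c1)[C@H]2c1cc(O[Si](C(C)C)(C(C)C)C(C)C)cc(O[Si](C(C)C)(C(C)C)C(C)C)c1 | intermediate
19 | pentakis(triisopropylsilyl) ether of bisisorhapontigenin B, (2S,3S), E alkene | COc1cc(/C=C/c2cc(O[Si](C(C)C)(C(C)C)C(C)C)c3c(c2)O[C@H](c2ccc(O[Si](C(C)C)(C(C)C)C(C)C)c(OC)c2)[C@H]3c2cc(O[Si](C(C)C)(C(C)C)C(C)C)cc(O[Si](C(C)C)(C(C)C)C(C)C)c2)ccc1O[Si](C(C)C)(C(C)C)C(C)C | intermediate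
20 | bisisorhapontigenin B, (2S,3S), E alkene | COc1cc(/C=C/c2cc(O)c3c(c2)O[C@H](c2ccc(O)c(OC)c2)[C@H]3c2cc(O)cc(O)c2)ccc1O | target

Total step count: 13. Longest linear sequence: 11 steps (steps 1, 2, 3, 5, 6, 7, 8, 9, 10, 12, 13, from vanillin).

Steps most likely to fail

Step 9. The carbene carbon is flanked by two ortho oxygen substituents. Slow metal carbene formation could let the diazo compound dimerise to the azine, or the twisted carbene could insert with poor facial selectivity, giving low enantiomeric purity at C3. The fallback sets out from ketone 10 and comes back at 15, replacing the carbene by an anionic ring closure and a resolution. Silylation of 10 (TIPSOTf, 2,6-lutidine) gives the silyl ether ketone F1. LiTMP in THF at −78 °C deprotonates the benzylic ether CH2, and the anion adds to the ketone to give the 3-hydroxy-2,3-dihydrobenzofuran F2 as a diastereomer mixture. Ionic hydrogenation with Et3SiH and TFA removes the tertiary benzylic hydroxyl through the C3 cation, and the same acid equilibrates C2 to trans, giving the racemate, that is 15 together with its (2R,3R) antipode F3. Preparative chromatography on a chiral stationary phase then delivers 15.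

Step 12. Borylation next to the ring oxygen (C7–H, where the tied-back oxygen shields little) could compete with C6–H. In the second stage the electron-rich aryl boronate could lose boron by protodeboronation faster than it transfers its aryl group to palladium. The fallback builds the handle in from the start; it sets out from benzyl alcohol 3 and comes back at 19. Purchased 4-bromo-2,6-dihydroxybenzaldehyde F4 is joined to 3 under the Mitsunobu conditions of step 3 to give the bromo monoether aldehyde F5. Addition of 8 at −78 °C gives the carbinol F6, MnO2 the ketone F7, hydrazine the hydrazone F8 and silylation the silyl ether hydrazone F9. Oxidation to the diazo compound F10 and rhodium-catalysed insertion give the cis 6-bromo dihydrobenzofuran F11, and acid equilibration gives the trans bromide F12. A Heck reaction of F12 with triisopropyl(2-methoxy-4-vinylphenoxy)silane F13 (from 2 by Wittig methylenation with Ph3P=CH2) under Pd(OAc)2, P(o-tol)3 and Et3N in DMF at 100 °C forms the same aryl–alkenyl bond with E selectivity and gives 19.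

Step 10. The C2 cation could lose the C3 proton (elimination to a triarylethene) and be re-protonated, eroding the C3 configuration, or the acid could start to cleave silyl ethers. The fallback moves the epimerisation to the end and drives it by a phenoxide instead of an acid; it sets out from 14 and comes back at 20. The cis compound 14 is taken through the conditions of step 12 to give the cis C6 boronate F14 (not isolated) and then the cis pentasilyl stilbene F15. Fluoride deprotection as in step 13 gives the 2-epimer of the target F16. With K2CO3 in MeOH under argon, the phenoxide of the C2 para-hydroxyphenyl group should open the ring to a para-quinone methide, and the ring A phenoxide should add back (5-exo-trig oxa-Michael addition) to give the thermodynamically preferred trans isomer 20, with C3 untouched.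

Further compounds
F1 | step 9 | [3,5-bis(triisopropylsilyloxy)phenyl](2-{[3-methoxy-4-(triisopropylsilyloxy)benzyl]oxy}-6-(triisopropylsilyloxy)phenyl)methanone | O=C(c1cc(O[Si](C(C)C)(C(C)C)C(C)C)cc(O[Si](C(C)C)(C(C)C)C(C)C)c1)c1c(O[Si](C(C)C)(C(C)C)C(C)C)cccc1OCc1ccc(O[Si](C(C)C)(C(C)C)C(C)C)c(OC)c1
F2 | step 9 | 3-[3,5-bis(triisopropylsilyloxy)phenyl]-2-[3-methoxy-4-(triisopropylsilyloxy)phenyl]-4-(triisopropylsilyloxy)-2,3-dihydro-1-benzofuran-3-ol (racemic diastereomer mixture) | c1cc(O[Si](C(C)C)(C(C)C)C(C)C)c2c(c1)OC(c1ccc(O[Si](C(C)C)(C(C)C)C(C)C)c(OC)c1)C2(O)c1cc(O[Si](C(C)C)(C(C)C)C(C)C)cc(O[Si](C(C)C)(C(C)C)C(C)C)c1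
F3 | step 9 | (2R,3R) antipode of 15, formed with 15 as the racemate | c1cc(O[Si](C(C)C)(C(C)C)C(C)C)c2c(c1)O[C@@H](c1ccc(O[Si](C(C)C)(C(C)C)C(C)C)c(OC)c1)[C@@H]2c1cc(O[Si](C(C)C)(C(C)C)C(C)C)cc(O[Si](C(C)C)(C(C)C)C(C)C)c1
F4 | step 12 | 4-bromo-2,6-dihydroxybenzaldehyde | O=Cc1c(O)cc(Br)cc1O
F5 | step 12 | 4-bromo-2-hydroxy-6-{[3-methoxy-4-(triisopropylsilyloxy)benzyl]oxy}benzaldehyde | O=Cc1c(O)cc(Br)cc1OCc1ccc(O[Si](C(C)C)(C(C)C)C(C)C)c(OC)c1
F6 | step 12 | racemic [3,5-bis(triisopropylsilyloxy)phenyl](4-bromo-2-hydroxy-6-{[3-methoxy-4-(triisopropylsilyloxy)benzyl]oxy}phenyl)methanol | OC(c1cc(O[Si](C(C)C)(C(C)C)C(C)C)cc(O[Si](C(C)C)(C(C)C)C(C)C)c1)c1c(O)cc(Br)cc1OCc1ccc(O[Si](C(C)C)(C(C)C)C(C)C)c(OC)c1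
F7 | step 12 | [3,5-bis(triisopropylsilyloxy)phenyl](4-bromo-2-hydroxy-6-{[3-methoxy-4-(triisopropylsilyloxy)benzyl]oxy}phenyl)methanone | O=C(c1cc(O[Si](C(C)C)(C(C)C)C(C)C)cc(O[Si](C(C)C)(C(C)C)C(C)C)c1)c1c(O)cc(Br)cc1OCc1ccc(O[Si](C(C)C)(C(C)C)C(C)C)c(OC)c1
F8 | step 12 | hydrazone of ketone F7 | NN=C(c1cc(O[Si](C(C)C)(C(C)C)C(C)C)cc(O[Si](C(C)C)(C(C)C)C(C)C)c1)c1c(O)cc(Br)cc1OCc1ccc(O[Si](C(C)C)(C(C)C)C(C)C)c(OC)c1
F9 | step 12 | silyl ether hydrazone of the bromo series | NN=C(c1cc(O[Si](C(C)C)(C(C)C)C(C)C)cc(O[Si](C(C)C)(C(C)C)C(C)C)c1)c1c(O[Si](C(C)C)(C(C)C)C(C)C)cc(Br)cc1OCc1ccc(O[Si](C(C)C)(C(C)C)C(C)C)c(OC)c1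
F10 | step 12 | diaryldiazomethane of the bromo series | [N-]=[N+]=C(c1cc(O[Si](C(C)C)(C(C)C)C(C)C)cc(O[Si](C(C)C)(C(C)C)C(C)C)c1)c1c(O[Si](C(C)C)(C(C)C)C(C)C)cc(Br)cc1OCc1ccc(O[Si](C(C)C)(C(C)C)C(C)C)c(OC)c1
F11 | step 12 | (2R,3S)-6-bromo-3-[3,5-bis(triisopropylsilyloxy)phenyl]-2-[3-methoxy-4-(triisopropylsilyloxy)phenyl]-4-(triisopropylsilyloxy)-2,3-dihydro-1-benzofuran (cis) | Brc1cc(O[Si](C(C)C)(C(C)C)C(C)C)c2c(c1)O[C@@H](c1ccc(O[Si](C(C)C)(C(C)C)C(C)C)c(OC)c1)[C@H]2c1cc(O[Si](C(C)C)(C(C)C)C(C)C)cc(O[Si](C(C)C)(C(C)C)C(C)C)c1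
F12 | step 12 | (2S,3S)-6-bromo-3-[3,5-bis(triisopropylsilyloxy)phenyl]-2-[3-methoxy-4-(triisopropylsilyloxy)phenyl]-4-(triisopropylsilyloxy)-2,3-dihydro-1-benzofuran (trans) | Brc1cc(O[Si](C(C)C)(C(C)C)C(C)C)c2c(c1)O[C@H](c1ccc(O[Si](C(C)C)(C(C)C)C(C)C)c(OC)c1)[C@H]2c1cc(O[Si](C(C)C)(C(C)C)C(C)C)cc(O[Si](C(C)C)(C(C)C)C(C)C)c1
F13 | step 12 | triisopropyl(2-methoxy-4-vinylphenoxy)silane | COc1cc(C=C)ccc1O[Si](C(C)C)(C(C)C)C(C)C
F14 | step 10 | C6 pinacol boronate of 14, (2R,3S) | CC1(C)OB(OC1(C)C)c1cc(O[Si](C(C)C)(C(C)C)C(C)C)c2c(c1)O[C@@H](c1ccc(O[Si](C(C)C)(C(C)C)C(C)C)c(OC)c1)[C@H]2c1cc(O[Si](C(C)C)(C(C)C)C(C)C)cc(O[Si](C(C)C)(C(C)C)C(C)C)c1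
F15 | step 10 | (2R,3S) cis isomer of 19 | COc1cc(/C=C/c2cc(O[Si](C(C)C)(C(C)C)C(C)C)c3c(c2)O[C@@H](c2ccc(O[Si](C(C)C)(C(C)C)C(C)C)c(OC)c2)[C@H]3c2cc(O[Si](C(C)C)(C(C)C)C(C)C)cc(O[Si](C(C)C)(C(C)C)C(C)C)c2)ccc1O[Si](C(C)C)(C(C)C)C(C)C
F16 | step 10 | (2R,3S) 2-epimer of bisisorhapontigenin B | COc1cc(/C=C/c2cc(O)c3c(c2)O[C@@H](c2ccc(O)c(OC)c2)[C@H]3c2cc(O)cc(O)c2)ccc1O
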